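Three constants read from Saturday's run place the peak of intermediate A in this flask, which repeats that recipe.

| flask | substrate | partner | remark | time |
|---|---|---|---|---|
| Saturday's | 1.9 M | 1.71 M | the very flask that is asked about, followed so far |  |
| flask | 1.9 M | 1.71 M |  | 25 min |

Saturday's run (percent of the substrate charged)

| time / min | intermediate A / % | target / % |
|---|---|---|
| 0.250 | 7.2 | 23.9 |
| 0.833 | 11.4 | 54.5 |
| 2.50 | 10.6 | 77.5 |
| 8.00 | 9.6 | 80.9 |

(readings scatter by 0.3 percentage points)

- the earlier runs were read with a standard deviation of 0.3 percentage points

- time, not beyond 25 min, at which the flask holds most intermediate A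
- the amount of intermediate A, in percent of the substrate charged, at that time

1. First instants. By 0.250 min, Saturday's flask holds 31.1% of the charge as intermediate A plus target. Counting the remainder as substrate gives a loss constant of 1.49 min⁻¹. Intermediate A takes a share of 23.2% of that loss, a selectivity measure.

2. Middle. By 0.833 min, that share should have fed intermediate A with 8.1 points, yet it rose by 4.2 points. The difference, taken over the mean [intermediate A], gives a pseudo-first-order drain constant of 0.711 min⁻¹.

3. Crossing. Assume that feed and drain both scale with [partner], so that partner cancels. Control then passes from feed to drain when [substrate]/[intermediate A] falls to the crossing ratio, 2.06.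

4. Peak. With [intermediate A] near the highest reading, 11.4%, the crossing needs 23.5% substrate, which the loss constant, taken as steady, puts at 0.972 min. This reckoning commits to that time and about that reading.

5. End. The later readings fall, to 9.6% at 8.00 min.

The forecast gives 1.2 min and 12%, later and higher than this reckoning, on the ground that “the fast early loss probably depends on partner”.

The flask gives 11.3% at 1.09 min.

    substrate → target (k = 0.0190 s⁻¹)
    partner ⇌ dormant form (K = 2.30, k = 0.00350 s⁻¹)
    partner + intermediate A ⇌ intermediate B (K = 1.70 M⁻¹, k = 0.0110 M⁻¹ s⁻¹)
    partner → decomposed reagent (k = 0.00210 s⁻¹)
    substrate + partner ⇌ intermediate A (K = 23.0 M⁻¹, k = 0.00410 M⁻¹ s⁻¹)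
    intermediate B → side product (k = 0.00320 s⁻¹)

Feed and drain both contain partner. At 1.09 min the flask holds 20.9% substrate, a [substrate]/[intermediate A] of 1.85. The peak is 0.722 of the level reckoned as share/(1+crossing ratio×share). For the neighbour flask with 0.68 M partner, the feed-to-target ratio is reckoned in proportion to the partner charge, which gives a share of 10.7%. The same crossing ratio and fraction then reckon 6.33% for that flask. That flask's simulated peak is 6.57%.

The data were generated by integration with constants of no real substance, and the scatter is random.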